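# Design of a synthesis of CNP0157505.1, (3R)-3,5,7-trihydroxy-3-[4-hydroxy-2-methoxy-3-prenylphenyl]-6-prenylchroman-4-one (23)

## The problem

Compound 23 is a (3R)-3-hydroxyisoflavanone: benzene ring A is fused to a dihydropyranone ring C (O1, the C2 methylene, C3, the C4 ketone), and ring B hangs from C3. C3 is the only stereocentre. It is fully substituted (hydroxyl, ring-B aryl, C2, C4) and has no neighbouring centre to relay configuration, so a reagent or catalyst must set it in the step that builds it. Once formed it is a tertiary α-ketol, benzylic to an electron-rich arene. Strong base can open it by retro-aldol loss of C2 as formaldehyde or by α-ketol shift, and strong acid can ionise it toward the isoflavone, so every later step has to be mild. Each arene carries a prenyl group on the carbon between two oxygens (C6 between O5 and O7, C3' between O2' and O4'). The alkenes rule out hydrogenolysis, electrophilic halogen sources and hot protic acid (chroman formation with a neighbouring free phenol), and free ortho-prenylphenols are sensitive to oxidants. Of the four phenolic oxygens only O2' is methylated, so ring B must enter with its two oxygens already differentiated, whereas ring A can stay symmetric for most of its life. The enabling feature is the bonding pattern of C3: one aryl bond, one bond to a carbon that can begin as an ester (C2), one C–O bond and one bond to a carbonyl carbon (C4). This is what the carbene carbon of an aryldiazoacetate acquires when an alcohol and an aldehyde add to it in succession. The remaining ring bond, O1–C8a, lies ortho to the C4 ketone and can be closed afterwards by displacing a fluoride.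

## Retrosynthesis

**23 back to 21 (no skeletal bond cut).** The three phenols are masked as methoxymethyl (MOM) ethers in 22 and the tertiary hydroxyl as a 4-methoxybenzyl (PMB) ether in 21. MOM is chosen because it also directs the lithiations that place the prenyl and formyl groups. PMB is chosen because it arrives as the O–H component of the key step and is removed oxidatively while the phenols are still protected. The forward steps must cleave a hindered tertiary benzyl ether without touching the prenylarenes, and then remove three acetals under acid mild enough for the α-ketol and the alkenes.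

**21 to 20: the O1–C8a bond.** Cutting the aryl ether gives the acyclic fluoro ketone 20, in which the primary hydroxyl on C2 attacks the carbon bearing fluorine. The neighbouring cut, O1–C2, would need a fourth phenolic oxygen on ring A that is distinguished from O5 and O7 throughout. A fluorine at C8a needs no protection, is small, and withdraws electron density from the aldehyde used earlier. The forward closure must be faster than retro-aldol loss of formaldehyde from the alkoxide.

**20 to 18: oxidation levels of C2 and C4.** In 18, C2 is a methyl ester and C4 a secondary benzylic alcohol. Reducing the ester first (to diol 19), while C4 is still an alcohol, avoids a ketone/ester selectivity problem. The benzylic alcohol is then oxidised in the presence of the primary one. Both C4 epimers converge at 20.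

**18 to 9 + 16 + 15: C3–O and C3–C4 (key cut).** Both bonds are cut at once, giving diazo ester 9 (ring B, C3 and C2), 4-methoxybenzyl alcohol 16 (the oxygen on C3) and aldehyde 15 (C4 and ring A). A stepwise aldol of a preformed α-alkoxy arylacetate enolate would make the same C3–C4 bond, but through a tetrasubstituted enolate of undefined geometry with no handle for absolute control. In the three-component mode the nucleophile is generated catalytically as an oxonium ylide that a chiral Brønsted acid can escort to the aldehyde. The precursors are three achiral pieces with no stereocentre. The forward reaction must trap the ylide with a hindered aldehyde faster than the ylide undergoes proton shift, and must control the face of C3.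

**9 back to 1: ring B.** The diazo group is traced to arylacetate 8 (diazo transfer). The aryl–CH bond of 8 is cut to aryl chloride 5 and dimethyl malonate 6 by way of aryl malonate 7. The prenyl–C3' bond of 5 is cut to prenyl bromide 3 and the MOM ether 2 of phenol 1, in which the carbon between the methoxy and MOM oxygens is the one a directed lithiation reaches. The halogen is carried from the start because the acetate arm must sit ortho to the methoxy group and para to the masked phenol. On a ring bearing only the two oxygens and the prenyl group, a second MOM-directed lithiation would go ortho to the MOM ether instead. Electrophilic halogenation could not distinguish two positions that are each para to one oxygen, and would endanger the alkene. A chloride survives n-butyllithium where a bromide would exchange. The forward sequence asks for lithiation between the oxygens without touching the chloride, and for arylation of a hindered, electron-rich aryl chloride.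

**15 back to 10: ring A.** The formyl–aryl bond is cut to fluoroarene 13, the prenyl–C6 bond to 11 and 3, and the two MOM ethers to the symmetric diol 10. Because 10 and 11 are symmetric, the two oxygens never need differentiating. Once the prenyl group is in place the two remaining ring positions of 13 are equivalent, so the formylation has no regiochemical choice. The one selectivity to secure is the first lithiation of 11, between the two MOM ethers and not next to fluorine.

## Roads not taken

**Alternative 1:** Ring A is taken apart at C4a–C5, C5–C6 and C7–C8, leaving a pyranone that already contains C3.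
- Forward step: irradiation of diazo ketone A2 triggers a Wolff rearrangement. The ketene function adds siloxyalkyne A3 in a [2+2] sense; the cyclobutenone opens, recloses by 6π electrocyclisation and tautomerises to A1.
- Merits: the polarity of A3 fixes the prenyl group at C6 between the new C5 phenol and the C7 silyl ether, so ring A raises no regiochemical question. O5 is born free and O7 differentiated.
- Weak points: C3 must already be present and enantiopure in A2, and nothing in this plan sets it, so the stereochemical problem is only moved into a longer linear sequence. A2 combines a vinylogous ester, an α-siloxy ketone and a diazo ketone. The methylene of A3 is both propargylic and allylic and prone to isomerise. The aryl ketone chromophore competes for the light.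
- Comparison: this road is better than the chosen plan in ring-A regiocontrol, which in the chosen plan rests on the lithiation selectivity of step 7. Against that, the chosen plan is convergent and creates C3 in the same step that joins the two halves.

**Alternative 2:** The two aryl–CH2 bonds of the prenyl groups (at C6 and C3') are cut.
- Forward step: the bis(1,1-dimethylallyl) ether A5 undergoes two aromatic Claisen rearrangements, each delivering a prenyl group to the free ortho carbon, to give A4.
- Merits: the alkenes appear late, so earlier steps need not tolerate them. Delivery from oxygen guarantees the positions next to O5 and O2' without any metalation.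
- Weak points: A5 requires tertiary alkylation of two hindered hydroxyls, one chelated to the C4 ketone and one ortho to the quaternary C3. In practice this means a propargyl ether and semi-hydrogenation at each site. The thermal rearrangement acts on a substrate that already holds the sensitive α-ketol. With C4a blocked, the C5 ether can also reach C8 through a Cope shift. A4 still needs selective methylation of O2' in the presence of O5 and the tertiary hydroxyl. The construction of the core and of C3 is left unanswered.
- Comparison: in regiocontrol of prenylation this road is at least as good as the chosen plan. The chosen plan offsets this by installing both prenyl groups in two early, high-precedent metalations on simple arenes (2 and 11) and exposing them afterwards only to mild reagents, and by answering the stereochemical question.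

**Alternative 3:** The C3–C4 bond is cut inside ring C.
- Forward step: a chiral triazolium-derived carbene adds to the aldehyde of keto aldehyde A7, and the acyl-anion equivalent attacks the tethered ring-B ketone. This closes ring C and sets C3 in A6, which is the same compound as 22.
- Merits: this is the best-precedented asymmetric entry to 3-hydroxychromanones. It forms the ring and the stereocentre in one catalytic step, needs no PMB group, and leaves one deprotection to 23 where the chosen plan needs five steps after its key step. In precedent and end-game economy it is superior.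
- Weak points: assembling A7 requires O-alkylation of one specific ring-A oxygen, so the three oxygens of a prenylated phloroglucinol aldehyde must be differentiated. It also requires an activated α-position on a ring-B ketone, made in the presence of a prenyl alkene. The aldehyde is flanked by two ortho oxygens and conjugated to three donors, the ketone bears an ortho-methoxyaryl group, and the acidic O–CH2–CO unit can undergo base-induced aldol condensation toward a 2-aroylbenzofuran.
- Comparison: the chosen plan's advantage is simpler fragments. Ring A comes from symmetric 10 with no phenol differentiation, fluorine replaces one ortho oxygen and makes aldehyde 15 less electron-rich, and the most likely by-product of its key step can be recycled through a stepwise aldol.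

Key step: step 9

Assumptions:
- Phenol 1 and diol 10 are taken as catalogue compounds.
- The sense of induction in step 9 cannot be predicted for this substrate pair. The (R)-acid is written; its enantiomer is to be used if the first sample, correlated at 21, proves to be (3S). The C4 carbinol of 18 and 19 is drawn (S) for definiteness; either epimer serves, since step 11 removes it.

## Route

Step 1
Reactants: 1 4-chloro-3-methoxyphenol
Product: 2 1-chloro-2-methoxy-4-(methoxymethoxy)benzene
Conditions: MOMCl, i-Pr2NEt, CH2Cl2, 0 °C to rt
Reagents that add atoms: chloromethyl methyl ether (MOMCl), COCCl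
Why: O-alkylation of the phenol with an α-chloro ether under amine base; the MOM ether masks O4' and is the directing group for step 2.

Step 2
Reactants: 2 1-chloro-2-methoxy-4-(methoxymethoxy)benzene; 3 1-bromo-3-methylbut-2-ene (prenyl bromide)
Product: 5 1-chloro-2-methoxy-4-(methoxymethoxy)-3-(3-methylbut-2-en-1-yl)benzene, via aryllithium 4 (not isolated)
Conditions: n-BuLi, THF, −40 to −10 °C; then CuBr·SMe2 (10 mol %), 3, −78 °C to rt
Reagents that add atoms: none
Why: Directed ortho-metalation removes the hydrogen flanked by the methoxy and MOM oxygens; the chloride does not exchange with n-BuLi at this temperature and sits meta to the lithiated carbon, so no aryne can form. Copper-assisted allylic substitution at the unhindered terminus of prenyl bromide gives the linear prenyl arene.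

Step 3
Reactants: 5 1-chloro-2-methoxy-4-(methoxymethoxy)-3-(3-methylbut-2-en-1-yl)benzene; 6 dimethyl malonate
Product: 7 dimethyl 2-[2-methoxy-4-(methoxymethoxy)-3-(3-methylbut-2-en-1-yl)phenyl]malonate
Conditions: Pd(dba)2 (2 mol %), P(t-Bu)3 (4 mol %), K3PO4, toluene, 90 °C
Reagents that add atoms: none
Why: Palladium-catalysed α-arylation of a malonate enolate; the bulky, electron-rich phosphine lets zerovalent palladium insert into the ortho-substituted, electron-rich aryl chloride, and the acidic product enolate resists a second arylation. K3PO4 leaves the MOM ether and the alkene untouched.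

Step 4
Reactants: 7 dimethyl 2-[2-methoxy-4-(methoxymethoxy)-3-(3-methylbut-2-en-1-yl)phenyl]malonate
Product: 8 methyl 2-[2-methoxy-4-(methoxymethoxy)-3-(3-methylbut-2-en-1-yl)phenyl]acetate
Conditions: LiCl, H2O, DMSO, 130 °C
Reagents that add atoms: none
Why: Krapcho dealkoxycarbonylation: chloride demethylates one ester, the aryl-stabilised carboxylate loses CO2 and water protonates the carbanion. The medium is neutral, so the acetal survives.

Step 5
Reactants: 8 methyl 2-[2-methoxy-4-(methoxymethoxy)-3-(3-methylbut-2-en-1-yl)phenyl]acetate
Product: 9 methyl 2-diazo-2-[2-methoxy-4-(methoxymethoxy)-3-(3-methylbut-2-en-1-yl)phenyl]acetate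
Conditions: p-ABSA, DBU, MeCN, 0 °C to rt
Reagents that add atoms: 4-acetamidobenzenesulfonyl azide (p-ABSA), CC(=O)Nc1ccc(cc1)S(=O)(=O)N=[N+]=[N-]
Why: Regitz diazo transfer: the benzylic ester enolate attacks the terminal nitrogen of the sulfonyl azide and the sulfonamide is expelled, giving a stable donor/acceptor diazo ester.

Step 6
Reactants: 10 5-fluorobenzene-1,3-diol
Product: 11 1-fluoro-3,5-bis(methoxymethoxy)benzene
Conditions: MOMCl, i-Pr2NEt, CH2Cl2, 0 °C to rt
Reagents that add atoms: chloromethyl methyl ether (MOMCl), COCCl
Why: Double O-alkylation of a symmetric diol; the two MOM ethers mask O5 and O7 and direct both later lithiations.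

Step 7
Reactants: 11 1-fluoro-3,5-bis(methoxymethoxy)benzene; 3 1-bromo-3-methylbut-2-ene (prenyl bromide)
Product: 13 5-fluoro-1,3-bis(methoxymethoxy)-2-(3-methylbut-2-en-1-yl)benzene, via aryllithium 12 (not isolated)
Conditions: n-BuLi, THF, −78 to −30 °C; then CuBr·SMe2 (10 mol %), 3, −78 °C to rt
Reagents that add atoms: none
Why: Directed ortho-metalation under coordination control: with n-BuLi alone the carbon held between two chelating MOM ethers should be lithiated in preference to the one between fluorine and a single MOM ether. The resulting aryllithium is para to fluorine and cannot lose LiF; copper-assisted substitution on prenyl bromide gives the linear product.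

Step 8
Reactants: 13 5-fluoro-1,3-bis(methoxymethoxy)-2-(3-methylbut-2-en-1-yl)benzene
Product: 15 6-fluoro-2,4-bis(methoxymethoxy)-3-(3-methylbut-2-en-1-yl)benzaldehyde, via aryllithium 14 (not isolated)
Conditions: n-BuLi, THF, −78 °C; DMF, −78 to 0 °C; then H2O
Reagents that add atoms: N,N-dimethylformamide, CN(C)C=O
Why: Second directed ortho-metalation followed by formylation with DMF: the two remaining ring hydrogens of 13 are equivalent and each is acidified by fluorine and a MOM ether. At −78 °C the ortho-fluoro aryllithium is stable toward aryne formation.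

Step 9
Reactants: 9 methyl 2-diazo-2-[2-methoxy-4-(methoxymethoxy)-3-(3-methylbut-2-en-1-yl)phenyl]acetate; 16 (4-methoxyphenyl)methanol (4-methoxybenzyl alcohol); 15 6-fluoro-2,4-bis(methoxymethoxy)-3-(3-methylbut-2-en-1-yl)benzaldehyde
Product: 18 methyl (2S,3S)-3-[6-fluoro-2,4-bis(methoxymethoxy)-3-(3-methylbut-2-en-1-yl)phenyl]-3-hydroxy-2-[2-methoxy-4-(methoxymethoxy)-3-(3-methylbut-2-en-1-yl)phenyl]-2-[(4-methoxybenzyl)oxy]propanoate, via oxonium ylide 17 (not isolated)
Conditions: 15 (1.5 equiv), Rh2(OAc)4 (2 mol %), (R)-3,3'-bis(2,4,6-triisopropylphenyl)-1,1'-binaphthyl-2,2'-diyl hydrogen phosphate (10 mol %), 4 Å molecular sieves, CH2Cl2, −20 °C; 9 and 16 (1.2 equiv) added over 3 h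
Reagents that add atoms: none
Why: Proposed new method: dirhodium tetraacetate converts 9 into an electrophilic divalent-rhodium carbene, the oxygen of 16 adds to it, and the oxonium ylide 17 (in equilibrium with its enol) adds through C3 to the carbonyl carbon of 15 while both partners are hydrogen-bonded to the chiral phosphoric acid, so that C3–O and C3–C4 form in one operation before a 1,2-proton shift can give the plain O–H insertion product. The closest known reaction type is the dirhodium/chiral Brønsted acid three-component coupling of aryldiazoacetates, benzylic alcohols and electron-poor aryl aldehydes or imines by trapping of protic oxonium ylides; an aldehyde with two ortho substituents and two alkoxy donors, combined with an ortho-methoxyaryl diazoacetate, lies outside that scope. No ring is closed. C3 is set by the chiral acid, which differentiates the two faces of the ylide carbon in the hydrogen-bonded transition state. C4 is formed as a carbinol whose configuration follows from the orientation of the aldehyde in the same assembly and is irrelevant because step 11 removes it, provided the material carried on is uniform at C3, which is why the major diastereomer is separated. The step needs trapping to outrun proton transfer: the ortho fluorine (smaller than an alkoxy group and electron-withdrawing) raises the electrophilicity of 15, 15 is used in excess and recoverable, 9 is added slowly at low temperature, and the 2'-methoxy group can hydrogen-bond the oxonium proton and retard its shift. It also needs O–H capture to win over cyclopropanation of the trisubstituted prenyl alkenes and over ylide formation at the acetal oxygens, which the much higher nucleophilicity of a free alcohol toward donor/acceptor carbenes should secure.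

Step 10
Reactants: 18 methyl (2S,3S)-3-[6-fluoro-2,4-bis(methoxymethoxy)-3-(3-methylbut-2-en-1-yl)phenyl]-3-hydroxy-2-[2-methoxy-4-(methoxymethoxy)-3-(3-methylbut-2-en-1-yl)phenyl]-2-[(4-methoxybenzyl)oxy]propanoate
Product: 19 (1S,2R)-1-[6-fluoro-2,4-bis(methoxymethoxy)-3-(3-methylbut-2-en-1-yl)phenyl]-2-[2-methoxy-4-(methoxymethoxy)-3-(3-methylbut-2-en-1-yl)phenyl]-2-[(4-methoxybenzyl)oxy]propane-1,3-diol
Conditions: LiBH4, THF, 0 °C to rt
Reagents that add atoms: none
Why: Chemoselective borohydride reduction of an α-alkoxy methyl ester, assisted by the neighbouring lithium alkoxide; aryl fluoride, acetals, benzyl ether and alkenes are inert. C3 keeps its configuration (the descriptor changes only because the ester becomes CH2OH), and low temperature suppresses retro-aldol cleavage.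

Step 11
Reactants: 19 (1S,2R)-1-[6-fluoro-2,4-bis(methoxymethoxy)-3-(3-methylbut-2-en-1-yl)phenyl]-2-[2-methoxy-4-(methoxymethoxy)-3-(3-methylbut-2-en-1-yl)phenyl]-2-[(4-methoxybenzyl)oxy]propane-1,3-diol
Product: 20 (2R)-1-[6-fluoro-2,4-bis(methoxymethoxy)-3-(3-methylbut-2-en-1-yl)phenyl]-3-hydroxy-2-[2-methoxy-4-(methoxymethoxy)-3-(3-methylbut-2-en-1-yl)phenyl]-2-[(4-methoxybenzyl)oxy]propan-1-one
Conditions: activated MnO2 (excess), CH2Cl2, rt
Reagents that add atoms: none
Why: MnO2 oxidises benzylic alcohols selectively and leaves the primary aliphatic alcohol; C3 has no hydrogen and cannot epimerise, and the C4 stereocentre is erased.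

Step 12
Reactants: 20 (2R)-1-[6-fluoro-2,4-bis(methoxymethoxy)-3-(3-methylbut-2-en-1-yl)phenyl]-3-hydroxy-2-[2-methoxy-4-(methoxymethoxy)-3-(3-methylbut-2-en-1-yl)phenyl]-2-[(4-methoxybenzyl)oxy]propan-1-one
Product: 21 (3R)-3-[2-methoxy-4-(methoxymethoxy)-3-(3-methylbut-2-en-1-yl)phenyl]-3-[(4-methoxybenzyl)oxy]-5,7-bis(methoxymethoxy)-6-(3-methylbut-2-en-1-yl)chroman-4-one
Conditions: K2CO3, DMF, 40 °C
Reagents that add atoms: none
Why: Intramolecular nucleophilic aromatic substitution (addition–elimination): the ortho ketone stabilises the Meisenheimer intermediate, fluoride is the best leaving group for this mechanism, and the primary alkoxide closes the six-membered ring. C3 has no hydrogen, so no elimination is possible, and the PMB ether prevents the tertiary oxygen from closing a five-membered ring instead.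

Step 13
Reactants: 21 (3R)-3-[2-methoxy-4-(methoxymethoxy)-3-(3-methylbut-2-en-1-yl)phenyl]-3-[(4-methoxybenzyl)oxy]-5,7-bis(methoxymethoxy)-6-(3-methylbut-2-en-1-yl)chroman-4-one
Product: 22 (3R)-3-hydroxy-3-[2-methoxy-4-(methoxymethoxy)-3-(3-methylbut-2-en-1-yl)phenyl]-5,7-bis(methoxymethoxy)-6-(3-methylbut-2-en-1-yl)chroman-4-one
Conditions: DDQ, CH2Cl2/pH 7 phosphate buffer, 0 °C to rt
Reagents that add atoms: none
Why: Oxidative PMB cleavage: DDQ abstracts hydride from the 4-methoxybenzylic position and water hydrolyses the oxocarbenium ion. All phenols are still MOM-protected, so the oxidative cyclisation of ortho-prenylphenols to chromenes cannot occur.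

Step 14
Reactants: 22 (3R)-3-hydroxy-3-[2-methoxy-4-(methoxymethoxy)-3-(3-methylbut-2-en-1-yl)phenyl]-5,7-bis(methoxymethoxy)-6-(3-methylbut-2-en-1-yl)chroman-4-one
Product: 23 (3R)-3,5,7-trihydroxy-3-[4-hydroxy-2-methoxy-3-(3-methylbut-2-en-1-yl)phenyl]-6-(3-methylbut-2-en-1-yl)chroman-4-one
Conditions: HCl (3 M aq.), MeOH, 40 °C
Reagents that add atoms: none
Why: Acid-catalysed acetal exchange with methanol removes the three MOM groups. Mild acid and a short reaction time keep the freed phenols from adding to the prenyl alkenes, and ionisation at C3 is disfavoured by the adjacent ketone.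

## Compound list

1 | 4-chloro-3-methoxyphenol | COc1cc(O)ccc1Cl | starting material
2 | 1-chloro-2-methoxy-4-(methoxymethoxy)benzene | COCOc1ccc(Cl)c(OC)c1 | intermediate
3 | 1-bromo-3-methylbut-2-ene (prenyl bromide) | CC(C)=CCBr | starting material
4 | 3-chloro-2-methoxy-6-(methoxymethoxy)phenyllithium | [Li]c1c(OC)c(Cl)ccc1OCOC | intermediate (not isolated)
5 | 1-chloro-2-methoxy-4-(methoxymethoxy)-3-(3-methylbut-2-en-1-yl)benzene | COCOc1ccc(Cl)c(OC)c1CC=C(C)C | intermediate
6 | dimethyl malonate | COC(=O)CC(=O)OC | starting material
7 | dimethyl 2-[2-methoxy-4-(methoxymethoxy)-3-(3-methylbut-2-en-1-yl)phenyl]malonate | COC(=O)C(C(=O)OC)c1ccc(OCOC)c(CC=C(C)C)c1OC | intermediate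
8 | methyl 2-[2-methoxy-4-(methoxymethoxy)-3-(3-methylbut-2-en-1-yl)phenyl]acetate | COC(=O)Cc1ccc(OCOC)c(CC=C(C)C)c1OC | intermediate
9 | methyl 2-diazo-2-[2-methoxy-4-(methoxymethoxy)-3-(3-methylbut-2-en-1-yl)phenyl]acetate | COC(=O)C(=[N+]=[N-])c1ccc(OCOC)c(CC=C(C)C)c1OC | intermediate
10 | 5-fluorobenzene-1,3-diol | Oc1cc(O)cc(F)c1 | starting material
11 | 1-fluoro-3,5-bis(methoxymethoxy)benzene | COCOc1cc(F)cc(OCOC)c1 | intermediate
12 | 4-fluoro-2,6-bis(methoxymethoxy)phenyllithium | [Li]c1c(OCOC)cc(F)cc1OCOC | intermediate (not isolated)
13 | 5-fluoro-1,3-bis(methoxymethoxy)-2-(3-methylbut-2-en-1-yl)benzene | COCOc1cc(F)cc(OCOC)c1CC=C(C)C | intermediate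
14 | 6-fluoro-2,4-bis(methoxymethoxy)-3-(3-methylbut-2-en-1-yl)phenyllithium | [Li]c1c(F)cc(OCOC)c(CC=C(C)C)c1OCOC | intermediate (not isolated)
15 | 6-fluoro-2,4-bis(methoxymethoxy)-3-(3-methylbut-2-en-1-yl)benzaldehyde | O=Cc1c(F)cc(OCOC)c(CC=C(C)C)c1OCOC | intermediate
16 | (4-methoxyphenyl)methanol (4-methoxybenzyl alcohol) | COc1ccc(CO)cc1 | starting material
17 | oxonium ylide from the carbene of 9 and alcohol 16 (carbanion at C3, protonated ether oxygen) | COC(=O)[C-](c1ccc(OCOC)c(CC=C(C)C)c1OC)[OH+]Cc1ccc(OC)cc1 | intermediate (not isolated)
18 | methyl (2S,3S)-3-[6-fluoro-2,4-bis(methoxymethoxy)-3-(3-methylbut-2-en-1-yl)phenyl]-3-hydroxy-2-[2-methoxy-4-(methoxymethoxy)-3-(3-methylbut-2-en-1-yl)phenyl]-2-[(4-methoxybenzyl)oxy]propanoate | COc1c([C@@]([C@@H](O)c2c(F)cc(OCOC)c(CC=C(C)C)c2OCOC)(OCc2ccc(OC)cc2)C(=O)OC)ccc(OCOC)c1CC=C(C)C | intermediate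
19 | (1S,2R)-1-[6-fluoro-2,4-bis(methoxymethoxy)-3-(3-methylbut-2-en-1-yl)phenyl]-2-[2-methoxy-4-(methoxymethoxy)-3-(3-methylbut-2-en-1-yl)phenyl]-2-[(4-methoxybenzyl)oxy]propane-1,3-diol | COc1c([C@@]([C@@H](O)c2c(F)cc(OCOC)c(CC=C(C)C)c2OCOC)(OCc2ccc(OC)cc2)CO)ccc(OCOC)c1CC=C(C)C | intermediate
20 | (2R)-1-[6-fluoro-2,4-bis(methoxymethoxy)-3-(3-methylbut-2-en-1-yl)phenyl]-3-hydroxy-2-[2-methoxy-4-(methoxymethoxy)-3-(3-methylbut-2-en-1-yl)phenyl]-2-[(4-methoxybenzyl)oxy]propan-1-one | COc1c([C@@](C(=O)c2c(F)cc(OCOC)c(CC=C(C)C)c2OCOC)(OCc2ccc(OC)cc2)CO)ccc(OCOC)c1CC=C(C)C | intermediate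
21 | (3R)-3-[2-methoxy-4-(methoxymethoxy)-3-(3-methylbut-2-en-1-yl)phenyl]-3-[(4-methoxybenzyl)oxy]-5,7-bis(methoxymethoxy)-6-(3-methylbut-2-en-1-yl)chroman-4-one | COc1c([C@@]2(OCc3ccc(OC)cc3)COc3cc(OCOC)c(CC=C(C)C)c(OCOC)c3C2=O)ccc(OCOC)c1CC=C(C)C | intermediate
22 | (3R)-3-hydroxy-3-[2-methoxy-4-(methoxymethoxy)-3-(3-methylbut-2-en-1-yl)phenyl]-5,7-bis(methoxymethoxy)-6-(3-methylbut-2-en-1-yl)chroman-4-one | COc1c([C@@]2(O)COc3cc(OCOC)c(CC=C(C)C)c(OCOC)c3C2=O)ccc(OCOC)c1CC=C(C)C | intermediate
23 | (3R)-3,5,7-trihydroxy-3-[4-hydroxy-2-methoxy-3-(3-methylbut-2-en-1-yl)phenyl]-6-(3-methylbut-2-en-1-yl)chroman-4-one | COc1c([C@@]2(O)COc3cc(O)c(CC=C(C)C)c(O)c3C2=O)ccc(O)c1CC=C(C)C | target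

## Step count and risk

Total: 14 steps. Longest linear sequence: 11 steps (steps 1–5 and 9–14, from 1). The ring-A branch is 3 steps (6–8).

**Step 9 (key step, carries the new-method label).** The most likely failure is that the 1,2-proton shift of the ylide outruns its addition to the hindered, donor-substituted aldehyde, so that plain O–H insertion dominates. A second failure would be insufficient or non-uniform facial control at C3. The fallback uses known chemistry only; it sets out from 9, 16 and 15 and returns at 21. The O–H insertion is run on purpose (Rh2(OAc)4, CH2Cl2, no aldehyde) to give the racemic α-(4-methoxybenzyloxy) arylacetate F1. Its lithium enolate (LiN(SiMe3)2, THF, −78 °C) is added to 15 to give the racemic aldol adduct F2. This is taken through the conditions of steps 10–12 as racemic diol F3, racemic ketone F4 and racemic chromanone F5. F5 is resolved by preparative chromatography on a chiral stationary phase into 21 and its (3S)-enantiomer F6.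

**Step 7.** The most likely failure is loss of regiocontrol: metalation at the carbon between fluorine and one MOM ether competes with metalation between the two MOM ethers, and the ortho-fluoro aryllithium then decomposes through an aryne on warming. The fallback sets out from 10 and returns at 13. Diol 10 is iodinated between the hydroxyls (I2, NaHCO3, water, 0 °C, as is known for resorcinol itself) to 5-fluoro-2-iodobenzene-1,3-diol F7. This is protected to 5-fluoro-2-iodo-1,3-bis(methoxymethoxy)benzene F8. Iodine–lithium exchange (n-BuLi, −78 °C) then gives 12 at the defined carbon, which is prenylated as in step 7.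

**Step 11.** The most likely failure is slow or incomplete oxidation, because the carbinol C–H is flanked by two ortho substituents and a quaternary carbon and cannot easily align with the arene; long exposure could then begin to consume the primary alcohol. The fallback sets out from 19 and returns at 20. The primary hydroxyl is silylated selectively (TBSCl, imidazole, DMF) to the tert-butyldimethylsilyl ether F9. The secondary alcohol is oxidised with Dess–Martin periodinane to the keto silyl ether F10. The silyl group is removed with HF·pyridine.

**Step 12.** The most likely failure is retro-aldol cleavage of the alkoxide (loss of C2 as formaldehyde, which would also erode C3) competing with ring closure, because the twisted ketone activates the fluoride only moderately. The fallback sets out from 20 and returns at 21. The primary alcohol is converted into the trimethylsilyl ether F11 (TMSCl, Et3N), and closure is triggered by a catalytic amount of CsF in DMF. Fluoride transfer from silicon releases the alkoxide only transiently, and the fluoride expelled in the substitution carries the chain, so no stoichiometric base is present.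

**Step 14.** The most likely failure is acid-promoted addition of the freed phenols to the neighbouring prenyl alkenes (chroman formation), with ionisation and dehydration at C3 toward the isoflavone on long exposure. The fallback sets out from 22 and returns at 23. The acetals are cleaved by Lewis-acid thiol exchange (ZnBr2, n-PrSH, CH2Cl2, 0 °C), which captures the methoxymethyl unit on sulfur within minutes and avoids a protic acid medium. No new isolated compound arises.

## Further compounds

F1 | step 9 | racemic methyl 2-[2-methoxy-4-(methoxymethoxy)-3-(3-methylbut-2-en-1-yl)phenyl]-2-[(4-methoxybenzyl)oxy]acetate | COC(=O)C(OCc1ccc(OC)cc1)c1ccc(OCOC)c(CC=C(C)C)c1OC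
F2 | step 9 | racemic methyl 3-[6-fluoro-2,4-bis(methoxymethoxy)-3-(3-methylbut-2-en-1-yl)phenyl]-3-hydroxy-2-[2-methoxy-4-(methoxymethoxy)-3-(3-methylbut-2-en-1-yl)phenyl]-2-[(4-methoxybenzyl)oxy]propanoate (both C4 epimers) | COc1c(C(C(O)c2c(F)cc(OCOC)c(CC=C(C)C)c2OCOC)(OCc2ccc(OC)cc2)C(=O)OC)ccc(OCOC)c1CC=C(C)C
F3 | step 9 | racemic 1-[6-fluoro-2,4-bis(methoxymethoxy)-3-(3-methylbut-2-en-1-yl)phenyl]-2-[2-methoxy-4-(methoxymethoxy)-3-(3-methylbut-2-en-1-yl)phenyl]-2-[(4-methoxybenzyl)oxy]propane-1,3-diol | COc1c(C(C(O)c2c(F)cc(OCOC)c(CC=C(C)C)c2OCOC)(OCc2ccc(OC)cc2)CO)ccc(OCOC)c1CC=C(C)C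
F4 | step 9 | racemic 1-[6-fluoro-2,4-bis(methoxymethoxy)-3-(3-methylbut-2-en-1-yl)phenyl]-3-hydroxy-2-[2-methoxy-4-(methoxymethoxy)-3-(3-methylbut-2-en-1-yl)phenyl]-2-[(4-methoxybenzyl)oxy]propan-1-one | COc1c(C(C(=O)c2c(F)cc(OCOC)c(CC=C(C)C)c2OCOC)(OCc2ccc(OC)cc2)CO)ccc(OCOC)c1CC=C(C)C
F5 | step 9 | racemic 3-[2-methoxy-4-(methoxymethoxy)-3-(3-methylbut-2-en-1-yl)phenyl]-3-[(4-methoxybenzyl)oxy]-5,7-bis(methoxymethoxy)-6-(3-methylbut-2-en-1-yl)chroman-4-one | COc1c(C2(OCc3ccc(OC)cc3)COc3cc(OCOC)c(CC=C(C)C)c(OCOC)c3C2=O)ccc(OCOC)c1CC=C(C)C
F6 | step 9 | (3S)-3-[2-methoxy-4-(methoxymethoxy)-3-(3-methylbut-2-en-1-yl)phenyl]-3-[(4-methoxybenzyl)oxy]-5,7-bis(methoxymethoxy)-6-(3-methylbut-2-en-1-yl)chroman-4-one | COc1c([C@]2(OCc3ccc(OC)cc3)COc3cc(OCOC)c(CC=C(C)C)c(OCOC)c3C2=O)ccc(OCOC)c1CC=C(C)C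
F7 | step 7 | 5-fluoro-2-iodobenzene-1,3-diol | Oc1cc(F)cc(O)c1I
F8 | step 7 | 5-fluoro-2-iodo-1,3-bis(methoxymethoxy)benzene | COCOc1cc(F)cc(OCOC)c1I
F9 | step 11 | (1S,2R)-3-[(tert-butyldimethylsilyl)oxy]-1-[6-fluoro-2,4-bis(methoxymethoxy)-3-(3-methylbut-2-en-1-yl)phenyl]-2-[2-methoxy-4-(methoxymethoxy)-3-(3-methylbut-2-en-1-yl)phenyl]-2-[(4-methoxybenzyl)oxy]propan-1-ol | COc1c([C@@]([C@@H](O)c2c(F)cc(OCOC)c(CC=C(C)C)c2OCOC)(OCc2ccc(OC)cc2)CO[Si](C)(C)C(C)(C)C)ccc(OCOC)c1CC=C(C)C
F10 | step 11 | (2R)-3-[(tert-butyldimethylsilyl)oxy]-1-[6-fluoro-2,4-bis(methoxymethoxy)-3-(3-methylbut-2-en-1-yl)phenyl]-2-[2-methoxy-4-(methoxymethoxy)-3-(3-methylbut-2-en-1-yl)phenyl]-2-[(4-methoxybenzyl)oxy]propan-1-one | COc1c([C@@](C(=O)c2c(F)cc(OCOC)c(CC=C(C)C)c2OCOC)(OCc2ccc(OC)cc2)CO[Si](C)(C)C(C)(C)C)ccc(OCOC)c1CC=C(C)C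
F11 | step 12 | (2R)-1-[6-fluoro-2,4-bis(methoxymethoxy)-3-(3-methylbut-2-en-1-yl)phenyl]-2-[2-methoxy-4-(methoxymethoxy)-3-(3-methylbut-2-en-1-yl)phenyl]-2-[(4-methoxybenzyl)oxy]-3-[(trimethylsilyl)oxy]propan-1-one | COc1c([C@@](C(=O)c2c(F)cc(OCOC)c(CC=C(C)C)c2OCOC)(OCc2ccc(OC)cc2)CO[Si](C)(C)C)ccc(OCOC)c1CC=C(C)C
F0 | step 14 | none | none
A1 | alternative 1 | (3R)-5-hydroxy-3-[2-methoxy-4-(methoxymethoxy)-3-(3-methylbut-2-en-1-yl)phenyl]-6-(3-methylbut-2-en-1-yl)-3-(triethylsilyloxy)-7-(triisopropylsilyloxy)chroman-4-one | COc1c([C@@]2(O[Si](CC)(CC)CC)COc3cc(O[Si](C(C)C)(C(C)C)C(C)C)c(CC=C(C)C)c(O)c3C2=O)ccc(OCOC)c1CC=C(C)C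
A2 | alternative 1 | (3R)-6-(2-diazoacetyl)-3-[2-methoxy-4-(methoxymethoxy)-3-(3-methylbut-2-en-1-yl)phenyl]-3-(triethylsilyloxy)-2,3-dihydro-4H-pyran-4-one | COc1c([C@@]2(O[Si](CC)(CC)CC)COC(C(=O)C=[N+]=[N-])=CC2=O)ccc(OCOC)c1CC=C(C)C
A3 | alternative 1 | triisopropyl[(5-methylhex-4-en-1-yn-1-yl)oxy]silane | CC(C)=CCC#CO[Si](C(C)C)(C(C)C)C(C)C
A4 | alternative 2 | (3R)-3,5-dihydroxy-3-[2-hydroxy-4-(methoxymethoxy)-3-(3-methylbut-2-en-1-yl)phenyl]-7-(methoxymethoxy)-6-(3-methylbut-2-en-1-yl)chroman-4-one | Oc1c([C@@]2(O)COc3cc(OCOC)c(CC=C(C)C)c(O)c3C2=O)ccc(OCOC)c1CC=C(C)C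
A5 | alternative 2 | (3R)-3-hydroxy-7-(methoxymethoxy)-3-[4-(methoxymethoxy)-2-(2-methylbut-3-en-2-yloxy)phenyl]-5-(2-methylbut-3-en-2-yloxy)chroman-4-one | C=CC(C)(C)Oc1cc(OCOC)ccc1[C@@]1(O)COc2cc(OCOC)cc(OC(C)(C)C=C)c2C1=O
A6 | alternative 3 | (3R)-3-hydroxy-3-[2-methoxy-4-(methoxymethoxy)-3-(3-methylbut-2-en-1-yl)phenyl]-5,7-bis(methoxymethoxy)-6-(3-methylbut-2-en-1-yl)chroman-4-one (identical with 22) | COc1c([C@@]2(O)COc3cc(OCOC)c(CC=C(C)C)c(OCOC)c3C2=O)ccc(OCOC)c1CC=C(C)C
A7 | alternative 3 | 2-{2-[2-methoxy-4-(methoxymethoxy)-3-(3-methylbut-2-en-1-yl)phenyl]-2-oxoethoxy}-4,6-bis(methoxymethoxy)-5-(3-methylbut-2-en-1-yl)benzaldehyde | O=Cc1c(OCC(=O)c2ccc(OCOC)c(CC=C(C)C)c2OC)cc(OCOC)c(CC=C(C)C)c1OCOC
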